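Find the mean working share of the enzyme before trusting any rate in a flask whose concentration falls as it runs.

| setting | zeta | eta | gamma | epsilon |
|---|---|---|---|---|
| starting material | 20 mM | 20 mM | 20 mM | 20 mM |
| gas | 4.9 mM (held) | 4.9 mM (held) | 4.9 mM (held) | 4.9 mM (held) |
| free enzyme | 6.6 µM | 6.6 µM | 6.6 µM | 6.6 µM |
| temperature | 25 °C |  | 0 °C | −25 °C |
| time | 10 d | 10 d | 10 d | 10 d |
| remark |  | at −25 °C until 50 h, from then on at 25 °C |  |  |

    first product → by-product carried off (k1 = 1.33 × 10⁻⁵ s⁻¹, Ea1 = 107 kJ mol⁻¹)
    free enzyme → unfolded enzyme (k2 = 2.00 × 10⁻⁷ s⁻¹, Ea2 = 208 kJ mol⁻¹)
    gas ⇌ second substrate, rate k3*(csat - [second substrate]) (k3 = 3.83 × 10⁻⁵ s⁻¹, csat = 4.9 mM)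
    first complex → loaded enzyme + first product (k4 = 0.00731 s⁻¹, Ea4 = 91.0 kJ mol⁻¹)
    second complex → free enzyme + target (k5 = 0.0404 s⁻¹, Ea5 = 82.0 kJ mol⁻¹)
    second substrate + loaded enzyme ⇌ second complex (K6 = 279 L mol⁻¹, k6 = 297 L mol⁻¹ s⁻¹, Ea6 = 36.0 kJ mol⁻¹, ΔH6 = −89.0 kJ mol⁻¹)
    free enzyme + first product ⇌ idle complex, settled at all times (K7 = 49 L mol⁻¹, ΔH7 = −84.0 kJ mol⁻¹)
    starting material + free enzyme ⇌ first complex (K8 = 24 L mol⁻¹, k8 = 7.66 L mol⁻¹ s⁻¹, Ea8 = 57.0 kJ mol⁻¹, ΔH8 = −49.0 kJ mol⁻¹)
    (constants at 25 °C)

* the flask that comes out highest in amount of target, in percent of the starting material charged, or "all alike" when all lie within 1.5 percentage points (zeta / eta / gamma / epsilon / all alike)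
* target at the end, in percent of the starting material charged, zeta
* target at the end, in percent of the starting material charged, eta
* target at the end, in percent of the starting material charged, gamma
* target at the end, in percent of the starting material charged, epsilon

- first product is meant together with its idle complex
- at the start none of second substrate is dissolved
- all constants are for 25 °C and move with temperature by the activation energies and enthalpies

Where does the enzyme sit in zeta? Steady flow through the round gives the first complex a Michaelis constant of 42.6 mM. The step from first complex is my rate-limiting step in zeta, since its constant lies below that of the step from second complex. The gas can deliver 16.2 mM d⁻¹, much more than the 1.33 mM d⁻¹ that an enzyme without later forms would draw at the start, so I take second substrate at saturation. Counting the two later forms of the working round, and setting idle complex aside in this reckoning, enzyme bound in the round is then 1.32 times the first complex. Calling that factor lam and the Michaelis constant cM, the share in first complex at concentration c is c/(cM + lam·c). At the charged concentration of zeta this is 29.0%.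

Can that start value stand for the run? Held for 10 d, it would convert 60.4% of the charge, so c(starting material) falls too far and the start value will not do.

Does the enzyme last? At that concentration 61.8% is free, and at that share unfolding costs 10.7% by the end, so the mean enzyme left is 94.7%. That gives a capacity, the constant of the step from first complex times the enzyme left times the time, of 39.5 mM.

Now I replace the curve by its mean. The mean c(starting material) must equal the charge minus the mean of what has been converted, which gives a quadratic with root 15.2 mM. The mean working share, the part of the charged enzyme in first complex at that mean concentration, is 24.3%. Capacity times this share converts 9.58 mM, or 47.9% of the charge in zeta.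

To check the error, I integrate the same rate law exactly: that conversion needs 10.2 d, longer than 10 d, so the mean reads slightly high.

Eta has 190 h warm, less than zeta. In epsilon the step from first complex slows at least as much as the step from second complex, whose factor is 780, because its activation energy is higher. The charged enzyme, with that factor, then gives a capacity in epsilon of at most 0.266% of the charge. I commit to zeta as highest, and gamma I leave unreckoned.

The forecast names zeta, with 47% for zeta, 40% for eta, 4.2% for gamma and 0.11% for epsilon, on the ground that “The first half-reaction (the step from the first complex) limits the rate throughout”. For zeta my figure lies 0.90 percentage points above it.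

The simulation gives 45.9% for zeta, 38.4% for eta, 4.36% for gamma and 0.109% for epsilon, so zeta comes out highest, 2 points below my reckoning.

The neighbouring flask is zeta with 50 mM of starting material, the time and all else held. The same steps give a mean enzyme of 96.6% and a capacity of 40.3 mM. The mean concentration is 41.4 mM, so the mean working share is 42.6%, above that of zeta. That reckons 34.3% of this larger charge, and the simulation gives 32.9% for the neighbouring flask.

The constants used here were set for the occasion; what happens was integrated by code.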